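(All runs come from a simulation for an exercise.)

Late in the maple run the electrophile still falls, from 18.1% at 25.0 h to 9.8% at 40.0 h, a read half-life of 16.9 h over that one stretch. The elm flask, the one asked about, has readings up to 6.00 h.

in all of them: nucleophile 1.98 M; free base 1.48 M
- elm: electrophile 0.99 M; the very flask that is asked about, followed so far
- maple: electrophile 0.66 M; run made earlier
- flask: electrophile 0.99 M; time 2.0 d

| run | time / h | electrophile / % | product / % |
|---|---|---|---|
| elm | 1.00 | 89.7 | 10.0 |
| elm | 2.00 | 81.3 | 18.9 |
| elm | 3.00 | 74.8 | 25.2 |
| elm | 4.00 | 68.7 | 31.0 |
| elm | 5.00 | 63.5 | 36.7 |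
| elm | 6.00 | 59.3 | 40.7 |
| maple | 3.00 | 73.6 | 26.3 |
| maple | 10.0 | 41.6 | 57.6 |
| maple | 15.0 | 30.4 | 69.2 |
| maple | 25.0 | 18.1 | 82.3 |
| maple | 40.0 | 9.8 | 89.6 |
| maple | 50.0 | 7.9 | 93.0 |

(readings scatter by 0.3 percentage points)

- part of the electrophile that has reacted at 2.0 d
- share of the unused nucleophile that is free and not bound as protonated nucleophile, at 2.0 d

- what was read earlier has a scatter of 0.3 percentage points, one standard deviation
- reactions considered so far: electrophile + nucleophile <-> acid set free + product; nucleophile + acid set free <-> protonated nucleophile; acid set free + free base <-> salt of the base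
- the earlier runs do not show how much of nucleophile is bound; that part of a forecast is a guess

The ladder starts with the fastest step. Acid set free is taken up before the first elm reading at 1.00 h. The sign is in the elm readings: the charged electrophile divided by what is left, minus one, divided by time, gives 0.115 h⁻¹ at the first reading and 0.114 h⁻¹ at the last. That second value is the starting constant, the pseudo-first-order constant at the charged nucleophile. Its constancy fits free [nucleophile] staying at twice [electrophile], as charged. Each electrophile therefore appears to cost two nucleophile: one reacts, and one is bound by the acid.

On the next rung, the elm electrophile halves at 8.77 h. By this reckoning a quarter remains at 26.3 h, earlier than the asked time. My reckoning leaves 15.4%, so 84.6% has reacted. The free share stays a guess, as the runs do not show bound nucleophile.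

The maple charge leaves spare nucleophile of 0.660 M after the two-for-one cost. This gives a tail half-life of 18.2 h, near the half-life read over the stretch above.

The forecast gives 82% reacted, below my reckoning, and 45% free, holding that “most of the acid seems to sit on the nucleophile”.

The flask gives 82.0% reacted and 40.9% free, so my reckoning stands 2.6 percentage points high.

    electrophile + nucleophile ⇌ acid set free + product (K = 0.630, k = 0.0574 L mol⁻¹ h⁻¹)
    nucleophile + acid set free ⇌ protonated nucleophile, settled at all times (K = 32.2 L mol⁻¹)
    acid set free + free base ⇌ salt of the base (K = 1.20 L mol⁻¹, k = 3.30 L mol⁻¹ h⁻¹)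

A neighbour flask is charged with 0.40 M of electrophile, the limiting reagent there. Its spare nucleophile is 1.18 M, which gives a tail half-life of 10.2 h. The asked time holds 4.72 such half-lives, which leave 3.79% of its electrophile. The neighbour flask shows 3.17% left, with 96.8% reacted. Its spare nucleophile is 59.6% of the charge, and its free nucleophile ends at 62.1%.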